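# Proposed synthesis of CNP0170897.4: a vinyl epoxide / enal (3+2) annulation under joint palladium and amine catalysis

Compound numbering used throughout: 1 syringaldehyde; 2 its benzyl ether; 3 the formylmethylene ylide; 4 the enal; 5 the epoxy aldehyde; 6 the vinyl epoxide; 7–9 species formed in the key step; 10 the tetrahydrofuran aldehyde; 11 the derived alcohol; 12 the C3 aldehyde; 13 the bis-benzyl ether of the target; 14 the target.

Ring locants in the discussion are O1, C2, C3, C4, C5, with C2 the carbon whose aryl group is cis to the neighbouring arm. The systematic names of 10 and 11 number the ring from the other side and are marked in the compound list.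

## Analysis of the target

Target 14 is a 2,5-diaryl-3,4-bis(hydroxymethyl)tetrahydrofuran: one oxolane ring, two identical 4-hydroxy-3,5-dimethoxyphenyl groups on C2 and C5, and hydroxymethyl arms on C3 and C4. In the numbering above, the four contiguous stereocentres are 2S,3S,4S,5R. The aryl groups are cis to each other, the arms are trans to each other, the C2 aryl is cis to the C3 arm, and the C5 aryl is trans to the C4 arm. The constitution is symmetrical but the configuration is not, so the two halves cannot be made by one symmetrical operation. The sensitive groups are the free 2,6-dimethoxyphenols (oxidation, quinone methide formation) and the doubly benzylic ring ether, which can ionise with epimerisation at C2 or C5 and can be hydrogenolysed. The hard part is the 2,3-cis relationship, the less stable arrangement, next to a trans,trans C3–C4–C5 sequence, together with control of absolute configuration. The strategy rests on two structural readings. O1–C5–C4 with the C4 arm is, at the aldehyde oxidation level, the oxa-Michael adduct of a cinnamaldehyde. C3 with its arm, next to the carbinol carbon C2, is the substituted terminus of an allyl unit after C-alkylation, if the vinyl group is taken as a latent hydroxymethyl group. Both halves are therefore C6–C3 units that can come from one enal.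

## Retrosynthetic reasoning

**14 to 13.** The last cut is at the two phenolic O–benzyl bonds. The phenols are masked throughout because free phenols would quench the alkoxide of the key step, would open the ring through quinone methides, and would not survive oxidative cleavage. Benzyl ethers tolerate zerovalent palladium, amines, hydride and periodate, and leave under neutral conditions.

**13 to 11 (through 12).** The C3 hydroxymethyl group is traced to a vinyl group by cleaving the C=C bond and reducing aldehyde 12. A vinyl group is what remains when a nucleophile attacks the substituted end of an allyl unit. The cost is one carbon atom, and the forward step must not let C3 epimerise while it is α to a carbonyl group.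

**11 to 10.** The C4 hydroxymethyl group is traced to a formyl group. The aldehyde is the handle through which an amine catalyst acts. It also makes C4 the one epimerisable centre, which in 10 sits trans to both neighbours, its stable orientation.

**10 to 6 and 4.** The ring is cut at O1–C5 and C3–C4. These are the two bonds that an oxygen/allyl-carbon three-atom unit can form with the two alkene carbons of an enal. The cut returns 4 intact and leaves O1, C2 and C3 with the vinyl group as epoxide 6. Cutting at C2 instead would destroy the one centre that can be brought in enantiopure. Cutting C3–C4 alone offers no handle for control. The gain is one ring, two skeletal bonds and three stereocentres (C3, C4, C5) in one convergent step. The forward reaction must deliver oxygen 1,4, carbon to the substituted allyl terminus, C3 cis to the C2 aryl, and C5 cis to the C2 aryl.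

**6 to 5.** The terminal C=C bond of 6 is cut back to the aldehyde of 5 (methylenation). The vinyl-bearing carbon of 6 loses its configuration in the allyl complex, so only the aryl-bearing carbon has to be secured, and that is fixed in 5.

**5 to 4.** Both oxirane C–O bonds are cut, which leads to asymmetric nucleophilic epoxidation of 4. An ylide-based epoxide synthesis from 2 is not shorter once its chiral reagent is counted. In such a route a cis-epoxide by-product would carry the opposite configuration at the aryl-bearing carbon, the only centre that is passed on. Epoxidation of 4 is stereospecific with respect to alkene geometry and makes 4 the precursor of both partners. C2 and C5 are mirror-related positions of a cis-diaryl ring, so oxygen must enter opposite faces of 4 here and in the key step, and the two amine catalysts are enantiomeric.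

**4 to 2 and 3.** The Cα=Cβ bond is cut: two-carbon Wittig homologation of aldehyde 2 with ylide 3.

**2 to 1.** The benzyl ether is cut back to syringaldehyde 1.

## Alternatives that were turned down

**Alternative 1: both aryl rings built last by (3+3) benzannulation.**
- Disconnection: each dimethoxyphenol ring is cut between its ortho CH carbons and the methoxy-bearing carbons. The partners are 1,3-dimethoxypropan-2-one A2 (phenol carbon and its two methoxylated neighbours) and bis-vinamidinium salt A3, a finished tetrahydrofuran with benzyloxymethyl arms on C3 and C4 and a bis(dimethylamino)trimethinium unit on C2 and on C5.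
- Forward key step: under a strong alkoxide base, two molecules of A2 condense through both α-carbons with the termini of the two vinamidinium units. Loss of the amine groups and of water aromatises both rings and gives bis-phenol A1. Hydrogenolysis of its two alkyl benzyl ethers would give the target.
- For it: no phenol protecting group is needed, and no electron-rich benzylic ether is present while the ring and stereocentres are made. On these two points it is stronger than the chosen route.
- Against it: the stereochemical problem is only moved. A3 must already hold all four stereocentres on a tetrahydrofuran with non-aromatic substituents at C2 and C5, for which no short controlled entry is evident. In A3 and the half-condensed intermediates, the C2 and C5 hydrogens sit on the central carbon of a push–pull system, so base can epimerise them and the enamine terminus can expel the ring oxygen. Two annulations must also succeed on one molecule.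
- Comparison: the chosen route offers ring formation and three stereocentres in one catalytic step from two C6–C3 units, where this alternative needs the complete stereodefined core before its key step.

**Alternative 2: chiral benzylic sulfonium ylide (4+1) annulation, then directed hydrogenation.**
- Disconnection: O1–C5 and C4–C5 are cut. C5 with its aryl group comes from sulfonium salt A6 (written with one enantiomer of a C2-symmetric thiolane), and O1, C2, C3, C4 from alkylidene ketoester A5. The hydrogens at C2 and C3 are added later.
- Forward key step: the ylide of A6 adds to C4 of A5, and the ketone enolate oxygen displaces the sulfide at the same carbon. This gives trans-4,5-dihydrofuran A4. After desilylation, hydroxyl-directed hydrogenation of the C2=C3 bond from the face of the C4 arm would set C2 and C3 together, followed by ester reduction and debenzylation.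
- For it: syn addition of hydrogen makes the 2,3-cis relationship a stereospecific consequence. On this point it is stronger than the chosen route, where C3 depends on ligand control over two allyl faces. The 4,5-trans outcome is the normal one for such annulations.
- Against it: the C2=C3 bond is tetrasubstituted, aryl-conjugated and deactivated as a vinylogous carbonate, a class that homogeneous directing catalysts rarely reduce. Heterogeneous catalysts would first remove the benzyl ethers and endanger the benzylic C5–O bond. Enantiocontrol by chiral sulfides in this annulation mode is less secure than in epoxidation, and cyclopropanation competes. A5 and A6 each need several steps, so the route is longer than eight steps.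
- Comparison: the chosen route offers a shorter sequence, uses one intermediate for both halves, and has no reduction that conflicts with the protecting groups.

**Alternative 3: three-component carbonyl ylide (3+2) cycloaddition onto a chiral fumarate.**
- Disconnection: O1–C2, C2–C3 and C4–C5 are cut, giving aldehyde 2 of the present route, aryldiazomethane A8 and dimenthyl fumarate A9, whose handedness is selected for the target ring configuration.
- Forward key step: a dirhodium tetracarboxylate turns A8 into a carbene that is captured by the carbonyl oxygen of 2. The resulting carbonyl ylide, symmetrical because both termini carry the same aryl group, adds suprafacially to A9 and gives A7. Hydride reduction of A7 would lead into 13 of the present route.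
- For it: it is the shortest route, about five steps. The relative configuration follows from symmetry and stereospecificity (trans esters from the fumarate, cis aryl groups from the extended ylide). On both points it is stronger than the chosen route.
- Against it: absolute control rests only on menthyl esters that are remote from the reacting carbons and conformationally free, with no Lewis acid to organise them. A near-statistical mixture of A7 and the diastereomer with the mirror-image ring must be expected. The three-component manifold competes with ylide closure to a stilbene oxide, addition to a second aldehyde to give a dioxolane, carbene dimerisation and cyclopropanation. The electron-rich A8 is unstable and must be generated in the flask.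
- Comparison: the chosen route offers a named, tunable control element for every stereocentre (an enantioenriched epoxide, an amine catalyst and a palladium ligand) at the price of three more steps.

Key step: step 5

Assumption: the sense in which the chiral phosphoramidite discriminates the two allyl faces cannot be derived with confidence when the substrate and the amine are chiral as well; whichever ligand antipode proves to be the matched one is taken.

## Steps

Step 1
Reactants: 1 syringaldehyde (4-hydroxy-3,5-dimethoxybenzaldehyde)
Product: 2 4-(benzyloxy)-3,5-dimethoxybenzaldehyde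
Conditions: BnBr, K2CO3, DMF, 60 °C
Reagents that add atoms: benzyl bromide, BrCc1ccccc1
Why: Williamson ether synthesis; the phenoxide of 1, although flanked by two methoxy groups, is alkylated readily by the benzylic bromide, and the aldehyde is inert to carbonate.

Step 2
Reactants: 2 4-(benzyloxy)-3,5-dimethoxybenzaldehyde; 3 (triphenylphosphoranylidene)acetaldehyde
Product: 4 (E)-3-[4-(benzyloxy)-3,5-dimethoxyphenyl]prop-2-enal
Conditions: toluene, 90 °C
Reagents that add atoms: none
Why: Wittig reaction with the stabilised ylide 3 should give the E-enal; heating is needed because 2 is an electron-rich aldehyde, and 3 is kept close to one equivalent so that 4 is not homologated a second time.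

Step 3
Reactants: 4 (E)-3-[4-(benzyloxy)-3,5-dimethoxyphenyl]prop-2-enal
Product: 5 (2S,3R)-3-[4-(benzyloxy)-3,5-dimethoxyphenyl]oxirane-2-carbaldehyde
Conditions: (S)-2-{bis[3,5-bis(trifluoromethyl)phenyl](trimethylsilyloxy)methyl}pyrrolidine (10 mol %), 35% aq. H2O2, CH2Cl2, rt
Reagents that add atoms: hydrogen peroxide, OO
Why: Amine-catalysed nucleophilic epoxidation of an enal (iminium activation for conjugate addition of H2O2, enamine activation for ring closure), a reaction established for cinnamaldehydes. On the usual shielding model the (S)-amine blocks the Re face of the β-carbon, so oxygen enters from the Si face and gives the 3R centre that becomes C2 of the target; closure on the E chain gives the trans epoxide.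

Step 4
Reactants: 5 (2S,3R)-3-[4-(benzyloxy)-3,5-dimethoxyphenyl]oxirane-2-carbaldehyde
Product: 6 (2R,3R)-2-[4-(benzyloxy)-3,5-dimethoxyphenyl]-3-vinyloxirane (trans)
Conditions: Ph3PCH3Br, KOtBu, THF, 0 °C; then 5, −78 °C to 0 °C
Reagents that add atoms: methyltriphenylphosphonium bromide, C[P+](c1ccccc1)(c1ccccc1)c1ccccc1.[Br-]
Why: Wittig methylenation; the non-stabilised ylide adds to the aldehyde much faster than it attacks the oxirane, and both stereocentres are untouched (the descriptor of the former C2 changes only because the priorities change).

Step 5
Reactants: 6 (2R,3R)-2-[4-(benzyloxy)-3,5-dimethoxyphenyl]-3-vinyloxirane; 4 (E)-3-[4-(benzyloxy)-3,5-dimethoxyphenyl]prop-2-enal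
Product: 10 (2R,3R,4R,5S)-2,5-bis[4-(benzyloxy)-3,5-dimethoxyphenyl]-4-vinyltetrahydrofuran-3-carbaldehyde, via π-allylpalladium alkoxide 7 (not isolated), via iminium ion 8 (not isolated), via tethered enamine 9 (not isolated)
Conditions: Pd2(dba)3·CHCl3 (2.5 mol %), O,O′-1,1′-binaphthyl-2,2′-diyl N,N-bis(1-phenylethyl)phosphoramidite (10 mol %; axis and both stereocentres of like configuration; the enantiomer that furnishes 10), (R)-2-[diphenyl(trimethylsilyloxy)methyl]pyrrolidine (20 mol %), PhCO2H (20 mol %), 4 (1.5 equiv), THF, 0 °C to rt
Reagents that add atoms: none
Why: Proposed new method: zerovalent palladium ionises the allylic C–O bond of 6 with inversion and leaves the aryl-bearing carbon untouched, giving zwitterion 7; its alkoxide oxygen adds to the β-carbon of iminium ion 8 (O1–C5) to give enamine 9, whose α-carbon attacks the substituted allyl terminus anti to palladium (C3–C4), and hydrolysis of the resulting iminium ion frees both catalysts; the closest known reaction types are palladium-catalysed (3+2) annulations of vinyl epoxides with doubly activated alkenes and amine/palladium (3+2) annulations of vinylcyclopropanes with enals, but an alkoxide–allyl zwitterion has not been paired with an iminium ion. The tetrahydrofuran ring closes in the C–C bond-forming event, 5-exo-trig with respect to the allyl unit (the vinyl group stays outside the ring) and with the enamine double bond exocyclic as well. C2 is carried over from 6, since its C–O and C–H bonds are never broken. C5 is set by the (R)-amine, which on the usual shielding model blocks the Si face of the β-carbon so that oxygen enters from the Re face (5R, aryl cis to the C2 aryl); the oxa-Michael addition is reversible, so a wrongly formed adduct can revert. C4 follows from suprafacial addition across the E double bond (formyl trans to the C5 aryl) and, being the only epimerisable centre, can also settle trans to both neighbours through the enamine of 10. C3 is the centre that needs real control: the two allyl faces exchange by η3–η1–η3 isomerisation at the CH2 terminus faster than ring closure, so the trans geometry of 6 is not transmitted, and the bulky monodentate ligand must favour the closure that puts the vinyl group cis to the C2 aryl, the contrasteric outcome known when nucleophiles tethered to such alkoxides close five-membered rings on equilibrating allyl complexes. The step needs 1,4- rather than 1,2-addition of the alkoxide and C-alkylation at the substituted terminus: the first is secured because 1,2-adducts (N,O-acetal, hemiacetal or vinyl dioxolane) keep an allylic C–O bond that palladium can re-ionise whereas the C3–C4 bond is irreversible, the second because only the substituted terminus allows a five-membered transition state.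

Step 6
Reactants: 10 (2R,3R,4R,5S)-2,5-bis[4-(benzyloxy)-3,5-dimethoxyphenyl]-4-vinyltetrahydrofuran-3-carbaldehyde
Product: 11 {(2R,3S,4R,5S)-2,5-bis[4-(benzyloxy)-3,5-dimethoxyphenyl]-4-vinyltetrahydrofuran-3-yl}methanol
Conditions: NaBH4, MeOH–CH2Cl2, 0 °C
Reagents that add atoms: none
Why: Chemoselective NaBH4 reduction of the aldehyde; it removes the carbonyl group that keeps C4 epimerisable and the ring open to retro-oxa-Michael cleavage, and creates no stereocentre.

Step 7
Reactants: 11 {(2R,3S,4R,5S)-2,5-bis[4-(benzyloxy)-3,5-dimethoxyphenyl]-4-vinyltetrahydrofuran-3-yl}methanol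
Product: 13 {(2S,3S,4S,5R)-2,5-bis[4-(benzyloxy)-3,5-dimethoxyphenyl]tetrahydrofuran-3,4-diyl}dimethanol, via aldehyde 12 (not isolated)
Conditions: OsO4 (2 mol %), NaIO4, 2,6-lutidine, dioxane–H2O (3:1), rt; extractive work-up; then NaBH4, MeOH, 0 °C
Reagents that add atoms: osmium tetroxide, O=[Os](=O)(=O)=O (oxygen of the new carbonyl group); sodium periodate, [Na+].[O-]I(=O)(=O)=O (reoxidant that restores that oxygen)
Why: Lemieux–Johnson oxidation of the only alkene, which spares the electron-rich arenes, followed by NaBH4 reduction; aldehyde 12 is reduced straight after work-up so that C3, now α to a carbonyl group and cis to the C2 aryl, has no time to epimerise.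

Step 8
Reactants: 13 {(2S,3S,4S,5R)-2,5-bis[4-(benzyloxy)-3,5-dimethoxyphenyl]tetrahydrofuran-3,4-diyl}dimethanol
Product: 14 {(2S,3S,4S,5R)-2,5-bis(4-hydroxy-3,5-dimethoxyphenyl)tetrahydrofuran-3,4-diyl}dimethanol (target)
Conditions: H2 (1 atm), 10% Pd/C, EtOAc–MeOH, rt
Reagents that add atoms: none
Why: Catalytic hydrogenolysis of the two aryl benzyl ethers; under neutral conditions these should cleave well before the benzylic C–O bonds of the ring, so the reaction is stopped once two equivalents of H2 are taken up, and no stereocentre is touched.

## Compound list

1 | syringaldehyde (4-hydroxy-3,5-dimethoxybenzaldehyde) | COc1cc(C=O)cc(OC)c1O | starting material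
2 | 4-(benzyloxy)-3,5-dimethoxybenzaldehyde | COc1cc(C=O)cc(OC)c1OCc1ccccc1 | intermediate
3 | (triphenylphosphoranylidene)acetaldehyde | O=CC=P(c1ccccc1)(c1ccccc1)c1ccccc1 | starting material
4 | (E)-3-[4-(benzyloxy)-3,5-dimethoxyphenyl]prop-2-enal | COc1cc(/C=C/C=O)cc(OC)c1OCc1ccccc1 | intermediate
5 | (2S,3R)-3-[4-(benzyloxy)-3,5-dimethoxyphenyl]oxirane-2-carbaldehyde (trans) | COc1cc([C@H]2O[C@@H]2C=O)cc(OC)c1OCc1ccccc1 | intermediate
6 | (2R,3R)-2-[4-(benzyloxy)-3,5-dimethoxyphenyl]-3-vinyloxirane (trans) | COc1cc([C@H]2O[C@@H]2C=C)cc(OC)c1OCc1ccccc1 | intermediate
7 | zwitterionic π-allylpalladium alkoxide from 6 (S at the carbinol carbon; drawn as the η1 form, ligand omitted) | COc1cc([C@@H]([O-])/C=C/C[Pd+])cc(OC)c1OCc1ccccc1 | intermediate (not isolated)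
8 | iminium ion of 4 with (R)-2-[diphenyl(trimethylsilyloxy)methyl]pyrrolidine | COc1cc(/C=C/C=[N+]2CCC[C@@H]2C(O[Si](C)(C)C)(c2ccccc2)c2ccccc2)cc(OC)c1OCc1ccccc1 | intermediate (not isolated)
9 | enamine formed by addition of the alkoxide of 7 to C5 of 8, still carrying the allylpalladium unit (η1 form, ligand omitted) | COc1cc([C@@H](O[C@H](/C=C/N2CCC[C@@H]2C(O[Si](C)(C)C)(c2ccccc2)c2ccccc2)c2cc(OC)c(OCc3ccccc3)c(OC)c2)/C=C/C[Pd+])cc(OC)c1OCc1ccccc1 | intermediate (not isolated)
10 | (2R,3R,4R,5S)-2,5-bis[4-(benzyloxy)-3,5-dimethoxyphenyl]-4-vinyltetrahydrofuran-3-carbaldehyde (target numbering: formyl on C4 trans to both neighbours, vinyl on C3 cis to the C2 aryl, aryl groups cis) | COc1cc([C@H]2O[C@@H](c3cc(OC)c(OCc4ccccc4)c(OC)c3)[C@H](C=O)[C@H]2C=C)cc(OC)c1OCc1ccccc1 | intermediate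
11 | {(2R,3S,4R,5S)-2,5-bis[4-(benzyloxy)-3,5-dimethoxyphenyl]-4-vinyltetrahydrofuran-3-yl}methanol (target numbering: hydroxymethyl on C4, vinyl on C3) | COc1cc([C@H]2O[C@@H](c3cc(OC)c(OCc4ccccc4)c(OC)c3)[C@H](CO)[C@H]2C=C)cc(OC)c1OCc1ccccc1 | intermediate
12 | (2S,3R,4S,5R)-2,5-bis[4-(benzyloxy)-3,5-dimethoxyphenyl]-4-(hydroxymethyl)tetrahydrofuran-3-carbaldehyde | COc1cc([C@H]2O[C@@H](c3cc(OC)c(OCc4ccccc4)c(OC)c3)[C@H](CO)[C@H]2C=O)cc(OC)c1OCc1ccccc1 | intermediate (not isolated)
13 | {(2S,3S,4S,5R)-2,5-bis[4-(benzyloxy)-3,5-dimethoxyphenyl]tetrahydrofuran-3,4-diyl}dimethanol | COc1cc([C@H]2O[C@@H](c3cc(OC)c(OCc4ccccc4)c(OC)c3)[C@H](CO)[C@H]2CO)cc(OC)c1OCc1ccccc1 | intermediate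
14 | {(2S,3S,4S,5R)-2,5-bis(4-hydroxy-3,5-dimethoxyphenyl)tetrahydrofuran-3,4-diyl}dimethanol | COc1cc([C@H]2O[C@@H](c3cc(OC)c(O)c(OC)c3)[C@H](CO)[C@H]2CO)cc(OC)c1O | target

## Step count and least certain steps

Total step count: 8. Longest linear sequence: 8 steps (1 → 2 → 4 → 5 → 6 → 10 → 11 → 13 → 14). Enal 4 enters twice, so no separate branch has to be prepared.

**Step 5 (key step, proposed new method).**
- Most likely failure: the alkoxide of 7 is consumed before it meets the iminium ion. Possible paths are hydride shift to an aryl allyl ketone, closure at the CH2 terminus, and irreversible N-allylation of the amine catalyst.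
- Second failure: closure on the other allyl face, giving the 2,3-trans ring, because three chiral elements (C2, the amine, the ligand) must cooperate.
- Fallback (known chemistry): the enal is replaced by a doubly activated alkene, for which the palladium-catalysed (3+2) annulation of vinyl epoxides is established. It sets out from 6 and 2, returns at 11, and costs two more steps.
  - Aldehyde 2 would be condensed with dimethyl malonate (Knoevenagel; piperidine, AcOH, toluene, reflux with removal of water) to dimethyl 2-[4-(benzyloxy)-3,5-dimethoxybenzylidene]malonate F1.
  - 6 and F1 with Pd2(dba)3·CHCl3 and the appropriate enantiomer of the same phosphoramidite in THF would give dimethyl 2,5-bis[4-(benzyloxy)-3,5-dimethoxyphenyl]-4-vinyldihydrofuran-3,3(2H)-dicarboxylate F2. C5 is set there by the reversible oxa-Michael step and C3 by the ligand.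
  - Krapcho demethoxycarbonylation (LiCl, wet DMSO, 140 °C) and equilibration with NaOMe in MeOH would give methyl 2,5-bis[4-(benzyloxy)-3,5-dimethoxyphenyl]-4-vinyltetrahydrofuran-3-carboxylate F3, with the ester trans to both neighbours.
  - LiAlH4 in THF would reduce F3 to 11.

**Step 3 (epoxidation of 4).**
- Most likely failure: slow conjugate addition, because the iminium ion of an electron-rich cinnamaldehyde is a weak electrophile. That leaves time for oxidative degradation of the amine by H2O2 and for ring opening of 5 at its benzylic carbon.
- Fallback: the oxygen is delivered by a metal-directed epoxidation of the allylic alcohol. It sets out from 4 and returns at 5.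
  - 4 would be reduced (NaBH4, CeCl3·7H2O, MeOH, 0 °C) to (E)-3-[4-(benzyloxy)-3,5-dimethoxyphenyl]prop-2-en-1-ol F4.
  - Sharpless asymmetric epoxidation (Ti(OiPr)4, D-(−)-diethyl tartrate, tBuOOH, 4 Å sieves, CH2Cl2, −20 °C) would give [(2R,3R)-3-[4-(benzyloxy)-3,5-dimethoxyphenyl]oxiran-2-yl]methanol F5.
  - Parikh–Doering oxidation (SO3·pyridine, DMSO, iPr2NEt, 0 °C) would give 5.

**Step 7 (oxidative cleavage and reduction).**
- Most likely failure: epimerisation at C3 of 12. It is driven by the fact that only the epimer, in which the formyl group and the C4 hydroxymethyl group become cis, can close to a cis-fused lactol. Base-induced loss of the ring oxygen from C2 is a second risk.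
- Fallback: the C4 hydroxyl is masked first so that this sink does not exist. It sets out from 11 and returns at 13.
  - 11 would be silylated (TBSCl, imidazole, DMF) to the tert-butyldimethylsilyl ether of 11 F6.
  - Cleavage as in step 7 would give the silylated C3 aldehyde F7, and NaBH4 would give the mono-silylated diol F8.
  - Bu4NF in THF would give 13.

**Step 8 (hydrogenolysis).**
- Most likely failure: over-reduction, that is hydrogenolytic opening of the ring at the doubly benzylic C2–O or C5–O bond once the aryl ethers are gone.
- Fallback: the benzyl groups are removed by Lewis-acid heterolysis instead of reduction. It sets out from 13 and returns at 14.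
  - 13 would be acetylated (Ac2O, pyridine) to the diacetate of 13 F9.
  - BCl3 with pentamethylbenzene in CH2Cl2 at −78 °C would give the diacetate of 14 F10.
  - K2CO3 in degassed MeOH would give 14.

## Further compounds

F1 | step 5 | dimethyl 2-[4-(benzyloxy)-3,5-dimethoxybenzylidene]malonate | COC(=O)C(=Cc1cc(OC)c(OCc2ccccc2)c(OC)c1)C(=O)OC
F2 | step 5 | dimethyl 2,5-bis[4-(benzyloxy)-3,5-dimethoxyphenyl]-4-vinyldihydrofuran-3,3(2H)-dicarboxylate (ring stereocentres as in 10) | COc1cc([C@H]2O[C@@H](c3cc(OC)c(OCc4ccccc4)c(OC)c3)C(C(=O)OC)(C(=O)OC)[C@H]2C=C)cc(OC)c1OCc1ccccc1
F3 | step 5 | methyl 2,5-bis[4-(benzyloxy)-3,5-dimethoxyphenyl]-4-vinyltetrahydrofuran-3-carboxylate (configuration of 10) | COc1cc([C@H]2O[C@@H](c3cc(OC)c(OCc4ccccc4)c(OC)c3)[C@H](C(=O)OC)[C@H]2C=C)cc(OC)c1OCc1ccccc1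
F4 | step 3 | (E)-3-[4-(benzyloxy)-3,5-dimethoxyphenyl]prop-2-en-1-ol | COc1cc(/C=C/CO)cc(OC)c1OCc1ccccc1
F5 | step 3 | [(2R,3R)-3-[4-(benzyloxy)-3,5-dimethoxyphenyl]oxiran-2-yl]methanol | COc1cc([C@H]2O[C@@H]2CO)cc(OC)c1OCc1ccccc1
F6 | step 7 | tert-butyldimethylsilyl ether of 11 | COc1cc([C@H]2O[C@@H](c3cc(OC)c(OCc4ccccc4)c(OC)c3)[C@H](CO[Si](C)(C)C(C)(C)C)[C@H]2C=C)cc(OC)c1OCc1ccccc1
F7 | step 7 | tert-butyldimethylsilyl ether of 12 | COc1cc([C@H]2O[C@@H](c3cc(OC)c(OCc4ccccc4)c(OC)c3)[C@H](CO[Si](C)(C)C(C)(C)C)[C@H]2C=O)cc(OC)c1OCc1ccccc1
F8 | step 7 | mono-tert-butyldimethylsilyl ether of 13 (silyl group on the C4 arm) | COc1cc([C@H]2O[C@@H](c3cc(OC)c(OCc4ccccc4)c(OC)c3)[C@H](CO[Si](C)(C)C(C)(C)C)[C@H]2CO)cc(OC)c1OCc1ccccc1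
F9 | step 8 | diacetate of 13 | COc1cc([C@H]2O[C@@H](c3cc(OC)c(OCc4ccccc4)c(OC)c3)[C@H](COC(C)=O)[C@H]2COC(C)=O)cc(OC)c1OCc1ccccc1
F10 | step 8 | diacetate of 14 (acetylated on both hydroxymethyl groups) | COc1cc([C@H]2O[C@@H](c3cc(OC)c(O)c(OC)c3)[C@H](COC(C)=O)[C@H]2COC(C)=O)cc(OC)c1O
A1 | alternative 1 | 4,4'-[3,4-bis(benzyloxymethyl)tetrahydrofuran-2,5-diyl]bis(2,6-dimethoxyphenol), target configuration | COc1cc([C@H]2O[C@@H](c3cc(OC)c(O)c(OC)c3)[C@H](COCc3ccccc3)[C@H]2COCc2ccccc2)cc(OC)c1O
A2 | alternative 1 | 1,3-dimethoxypropan-2-one | COCC(=O)COC
A3 | alternative 1 | 3,4-bis(benzyloxymethyl)tetrahydrofuran-2,5-diyl bis[1,3-bis(dimethylamino)trimethinium] bis(hexafluorophosphate), ring configuration as in the target | CN(C)C=C(C=[N+](C)C)[C@H]1O[C@@H](C(C=[N+](C)C)=CN(C)C)[C@H](COCc2ccccc2)[C@H]1COCc1ccccc1.F[P-](F)(F)(F)(F)F.F[P-](F)(F)(F)(F)F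
A4 | alternative 2 | methyl trans-2,5-bis[4-(benzyloxy)-3,5-dimethoxyphenyl]-4-[(tert-butyldimethylsilyloxy)methyl]-4,5-dihydrofuran-3-carboxylate, single enantiomer | COC(=O)C1=C(c2cc(OC)c(OCc3ccccc3)c(OC)c2)O[C@@H](c2cc(OC)c(OCc3ccccc3)c(OC)c2)[C@@H]1CO[Si](C)(C)C(C)(C)C
A5 | alternative 2 | methyl 2-[4-(benzyloxy)-3,5-dimethoxybenzoyl]-4-(tert-butyldimethylsilyloxy)but-2-enoate | COC(=O)C(=CCO[Si](C)(C)C(C)(C)C)C(=O)c1cc(OC)c(OCc2ccccc2)c(OC)c1
A6 | alternative 2 | (2R,5R)-1-[4-(benzyloxy)-3,5-dimethoxybenzyl]-2,5-dimethylthiolan-1-ium tetrafluoroborate | C[C@@H]1CC[C@@H](C)[S+]1Cc1cc(OC)c(OCc2ccccc2)c(OC)c1.F[B-](F)(F)F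
A7 | alternative 3 | dimenthyl 2,5-cis-2,5-bis[4-(benzyloxy)-3,5-dimethoxyphenyl]tetrahydrofuran-3,4-trans-dicarboxylate, target ring configuration | COc1cc([C@H]2O[C@@H](c3cc(OC)c(OCc4ccccc4)c(OC)c3)[C@H](C(=O)OC3CC(C)CCC3C(C)C)[C@H]2C(=O)OC2CC(C)CCC2C(C)C)cc(OC)c1OCc1ccccc1
A8 | alternative 3 | [4-(benzyloxy)-3,5-dimethoxyphenyl]diazomethane | COc1cc(C=[N+]=[N-])cc(OC)c1OCc1ccccc1
A9 | alternative 3 | dimenthyl fumarate, single enantiomer (menthyl stereochemistry not shown here or in A7) | O=C(/C=C/C(=O)OC1CC(C)CCC1C(C)C)OC1CC(C)CCC1C(C)C
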